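If a rate dies away by a steady proportion each minute, the product still to come after the last reading is the last rate times the time in which the rate shrinks by a factor of e. I wanted that time for Friday's flask, which has the charge of Sunday's run.

| flask | starting material | partner | time |
|---|---|---|---|
| Sunday's | 300 mM | 600 mM |  |
| Saturday's | 120 mM | 420 mM |  |
| Monday's | 450 mM | 600 mM |  |
| Friday's | 300 mM | 600 mM | 88 min |

| run | time / min | [product] / mM |
|---|---|---|
| Sunday's run | 2.7 | 17 |
| Sunday's run | 8.1 | 55 |
| Sunday's run | 15 | 83 |
| Sunday's run | 24 | 106 |
| Sunday's run | 35 | 125 |
| Saturday's run | 2.7 | 1 |
| Saturday's run | 8.1 | 24 |
| Saturday's run | 15 | 44 |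
| Saturday's run | 24 | 63 |
| Saturday's run | 35 | 65 |
| Monday's run | 2.7 | 15 |
| Monday's run | 8.1 | 63 |
| Monday's run | 15 | 112 |
| Monday's run | 24 | 125 |
| Monday's run | 35 | 146 |

(standard deviation of a reading: 4 mM)

- the power of [starting material] that the first rate follows, about the charge of the Sunday's run; measure it at two percent of starting material made into product (one fixed amount of product, the same in the runs compared)
- the power of [partner] that the first rate follows, about the charge of the Sunday's run; measure it at two percent of starting material made into product
- product in the Friday's run at 88 min, as a share of the starting material charged

- Overall: starting material + partner -> product.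
- Constant volume, constant temperature.
- Bound and free are read together.
- "The second partner" is partner.
- An order is taken over about fifteen percent of the charge, up and down.

From Sunday's readings I took a rate of 5.37 mM/min between 2.7 min and 15 min, and 2.10 mM/min between 15 min and 35 min, which was slower. The centres of those windows lay 16.1 min apart, so dividing that gap by the logarithm of the rate ratio gave 17.2 min. This is the fall time.

Carried on from the later centre, the rate at 35 min stood near 1.17 mM/min. Up to 88 min I reckoned that this would add 19.3 mM to the reading of 125 mM, so my estimate for Friday's flask was 144 mM, or 48.1 % of its starting material.

The weak link was the fall time, which rested on one curve with a scatter of 4 mM. I reforged it on Saturday's run, read the same way: 3.50 mM/min and 1.05 mM/min gave 13.4 min, shorter. Put into Sunday's tail, although Saturday's charge differs, it gave 46.0 %, and I committed to the span between my two estimates for Friday's flask.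

The forecast stood higher, at 57 % (from 48 % to 66 %), with orders of 0.4 in starting material and 0.8 in partner. Its ground for the share was: “Extrapolating Sunday's curve to 88 min gives about 165–180 mM, or roughly 57%.”

Friday's flask gave 47.7 %, and the orders about Sunday's charge were 0.57 in starting material and 0.29 in partner.

    starting material ⇌ intermediate + by-product (0.07860 /min, 2.424 /M/min)
    intermediate + partner → product (1.872 /M/min)
    2 partner ⇌ idle reagent dimer, settled at all times (12.90 /M)
    2 starting material → homo dimer (0.2022 /M/min)

Friday's flask stood there mainly because of the conversion of starting material into homo dimer: the same run without that step gave 85.8 % instead of 47.7 %. Friday's flask ended 18.0 mM above Sunday's last reading, against the 19.3 mM reckoned from the fall time. On Saturday's run, the fall time of 13.4 min, with the rate carried back to 15 min and the 44 mM read there, put product at half of the starting material charged at 25.4 min, and Saturday's flask reached that amount at 25.2 min.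

All runs stem from a simulated flask on assumed constants; noise was put on by code.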